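Sunday's run and Thursday's run already show the two hands parting: after 4.00 h, Thursday's run holds more left-handed product than right-handed product, 45.0 % against 9.2 %.

| flask | left-handed substrate | right-handed substrate | coupling partner | temperature | remark | time |
|---|---|---|---|---|---|---|
| Sunday's | 0.10 M | 0.10 M | 1.3 equiv | −20 °C | run made earlier |  |
| Thursday's | 0.10 M | 0.10 M | 3 equiv | −5 °C | run made earlier |  |
| elm | 0.10 M | 0.10 M | 2.00 equiv |  | at 5 °C until 5.0 h, from then on at −15 °C | 10 h |
| larch | 0.10 M | 0.10 M | 2.00 equiv | −15 °C |  | 10 h |
| maple | 0.10 M | 0.10 M | 2.00 equiv | 5 °C |  | 10 h |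

| run | time / h | left-handed product / % | right-handed product / % | left-handed substrate / % |
|---|---|---|---|---|
| Sunday's | 0.667 | 2.9 | 0 | 47.3 |
| Sunday's | 1.00 | 6.6 | 0 | 45.0 |
| Sunday's | 1.33 | 6.9 | 0 | 41.1 |
| Sunday's | 2.50 | 11.1 | 0.7 | 36.8 |
| Sunday's | 3.00 | 13.9 | 0.1 | 35.8 |
| Sunday's | 5.00 | 19.0 | 0.1 | 28.0 |
| Sunday's | 8.00 | 25.2 | 1.2 | 25.4 |
| Thursday's | 0.250 | 11.1 | 1.6 | 41.9 |
| Thursday's | 0.833 | 25.6 | 1.6 | 24.6 |
| Thursday's | 1.50 | 35.6 | 3.0 | 14.5 |
| Thursday's | 2.00 | 39.0 | 6.9 | 11.6 |
| Thursday's | 3.00 | 41.6 | 8.1 | 6.0 |
| Thursday's | 4.00 | 45.0 | 9.2 | 3.6 |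
| Thursday's | 5.00 | 45.6 | 8.2 | 1.1 |

(readings scatter by 1 percentage point)
- coupling partner is single-handed; left-handed substrate and right-handed substrate are mirror images of each other, charged as a racemate, each of them at the stated concentration
- the handed part of coupling partner does not stay in what it makes, so the products of the two hands are mirror images too
- the best flask by share of left-handed product in all that became left-handed product or right-handed product; "all alike" if 1.5 percentage points covers them all (elm / larch / maple / all alike)
- share of left-handed product in all that became left-handed product or right-handed product, elm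
- share of left-handed product in all that became left-handed product or right-handed product, larch
- share of left-handed product in all that became left-handed product or right-handed product, maple

1. Both hands meet the same coupling partner, so its curve cancels in the ratio of their logarithmic losses. That ratio is the selectivity factor s: ln(fraction of left-handed substrate remaining) over ln(fraction of right-handed substrate remaining). With f the left-handed fraction remaining, the asked share is y = (1−f)/(2−f−f^(1/s)).

2. Sunday's last reading gives 27.9, and Thursday's reading at 4.00 h gives 12.9. Thursday's last reading is set aside, since its left-handed substrate, 1.1 %, lies at the scatter of 1 percentage point. Taking ln s as linear in temperature gives s_L = 21.6 at −15 °C and s_M = 7.76, the selectivity factor at 5 °C.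

Objection: Sunday's right-handed product, 1.2 %, barely clears the scatter of 1 point, and s_M lies outside the runs.

3. The rule still needs f, so the partner curve is replaced by its mean. Thursday's mean partner gives k = 2.68 /M/h, Sunday's 0.817 /M/h. The same interpolation gives 1.21 /M/h for larch and 5.90 /M/h at 5 °C.

4. In larch, a mean partner lying half a substrate charge below the start gives f = 16.2 %, so y = 91.2 %.

Objection: a mean is crude. The exact integral gives f = 17.5 % and y = 91.4 %, so the error barely reaches the share. With Thursday's factor in place of s_L, larch still gives 86.5 %.

5. In the warm flasks both hands eat partner, so its mean is taken as one substrate charge, a rougher guess. Maple gives f = 0.274 % and y = 65.2 %. Elm at its change gives f = 5.23 % and y = 75.0 %, and its cold half has little left-handed substrate to work on. Even with Thursday's factor, larch stands higher than elm, and elm higher than maple, so the reckoning commits to larch.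

The forecast said larch, with 77.5 % for elm, 93.5 % for larch and 71 % for maple, “because cold favours left and stops right-hand leakage”.

The flasks give larch: 78.2 % for elm, 91.3 % for larch, 75.7 % for maple.

    coupling partner + left-handed substrate → left-handed product (k = 6.97 /M/h, Ea = 47.0 kJ/mol)
    coupling partner + right-handed substrate → right-handed product (k = 0.875 /M/h, Ea = 77.0 kJ/mol)
    left-handed substrate ⇌ achiral form (K = 0.401, k = 0.124 /h, Ea = 91.0 kJ/mol, ΔH = −27.0 kJ/mol)
    right-handed substrate ⇌ achiral form (K = 0.401, k = 0.124 /h, Ea = 91.0 kJ/mol, ΔH = −27.0 kJ/mol)
    achiral form → decomposed reagent (k = 0.155 /h, Ea = 92.0 kJ/mol)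
    coupling partner ⇌ dormant form (K = 0.483, k = 0.278 /h, Ea = 87.0 kJ/mol, ΔH = −21.0 kJ/mol)
    (constants at 5 °C)

Maple kept 6.3 % of its left-handed substrate at 10.0 h, far more than the reckoned 0.274 %; with that simulated fraction, s_M returns 75.8 %. Elm at its change, with 9.91 % of its left-handed substrate remaining, returns 77.8 % against a simulated 78.2 %. Part of the high share in larch comes from the length of the run, stopped at 10 h: left until 100 h, larch goes from 91.3 % to 79.5 %.

Readings and results are simulated with made-up constants; noise was put on by code.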